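**Retrosynthetic overview**

- The route rests on the unit C14(OAc)–C13H2–C12(OH)(CH3) of the 14-membered carbocycle (C1–C14, fused at C2–C4 to the butenolide). With its quaternary carbinol at C12 it is the retron of an isoxazoline that bridges C12 (O) and C14 (C=N).
- Acetate removal, 1,3-anti reduction and N–O cleavage lead back to that isoxazoline. It is disconnected at C13–C14 and C12–O into a C14 nitrile oxide and the terminal C12=C13 bond of a 2-methyl-1,3-diene.
- Ring order: the butenolide is closed first by ring-closing metathesis (C3=C4). The isoxazoline and the 14-membered carbocycle then close together in one cycloaddition, and the isoxazoline is opened afterwards.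
- The seco-oxime comes from a west allylic alcohol (C14, C1, C2, C3; Evans syn-aldol) esterified with an east 2-methylene acid (C4–C11). The diene is completed by Takai iodo-olefination and Suzuki coupling (C11–C12).
- The east acid comes from methyl hydrogen (R)-3-methylglutarate (C6–C10, C8 stereocentre) and 2-(bromomethyl)acrylic acid (indium Barbier, C5–C6). C6 is carried as a silyl ether and oxidised together with C14 just before the oxime is made.

Key step: step 18

Remark on the chemistry: all intermediates use the carbocycle numbering of the target (C1 CH–isopropyl, C2 CH–O, C3=C4 butenolide alkene, C5, C6 ketone, C7, C8 CH–CH3, C9, C10=C11, C12 C(OH)CH3, C13, C14 CH–OAc). The C6 carbinol made in step 10 is carried as a mixture of epimers until step 16 removes that stereocentre. The aldoxime of step 17 is an E/Z mixture, and both isomers give the same nitrile oxide.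

**Route**

Step 1
Reactants: 1 (S)-4-benzyloxazolidin-2-one; 2 isovaleryl chloride
Product: 3 (S)-4-benzyl-3-(3-methylbutanoyl)oxazolidin-2-one
Conditions: Et3N, DMAP (cat.), CH2Cl2, 0 °C to rt
Reagents that add atoms: none
Why: DMAP-catalysed N-acylation of the oxazolidinone by the acid chloride gives the Evans imide without touching the stereocentre of the auxiliary.

Step 2
Reactants: 3 (S)-4-benzyl-3-(3-methylbutanoyl)oxazolidin-2-one; 4 acrolein
Product: 6 (S)-4-benzyl-3-[(2S,3R)-3-hydroxy-2-isopropylpent-4-enoyl]oxazolidin-2-one, via (Z)-boron enolate 5 (not isolated)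
Conditions: Bu2BOTf, Et3N, CH2Cl2, -78 to 0 °C; then 4, -78 to 0 °C; pH 7 buffer, MeOH, H2O2, 0 °C
Reagents that add atoms: none
Why: Evans syn-aldol reaction, in which the (Z)-dibutylboron enolate reacts through a closed Zimmerman–Traxler chair on the face away from the benzyl group and so sets C1 and C2 (syn, absolute sense from the (S)-auxiliary) in one step.

Step 3
Reactants: 6 (S)-4-benzyl-3-[(2S,3R)-3-hydroxy-2-isopropylpent-4-enoyl]oxazolidin-2-one
Product: 7 (2R,3R)-2-isopropylpent-4-ene-1,3-diol
Conditions: LiBH4, MeOH (1 equiv), THF, 0 °C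
Reagents that add atoms: none
Why: Reductive cleavage of the imide, in which borohydride attacks the exocyclic carbonyl (C14), releases the auxiliary and gives the 1,3-diol without epimerising C1.

Step 4
Reactants: 7 (2R,3R)-2-isopropylpent-4-ene-1,3-diol
Product: 8 (3R,4R)-4-{[(tert-butyldimethylsilyl)oxy]methyl}-5-methylhex-1-en-3-ol
Conditions: TBSCl (1.05 equiv), imidazole, CH2Cl2, 0 °C
Reagents that add atoms: tert-butyldimethylsilyl chloride, CC(C)(C)[Si](C)(C)Cl
Why: Selective silyl ether formation, since the unhindered primary C14 hydroxyl is silylated much faster than the secondary allylic C2 hydroxyl next to the C1 branch.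

Step 5
Reactants: 9 methyl hydrogen (R)-3-methylglutarate
Product: 11 (S)-4-methyltetrahydro-2H-pyran-2-one, via hydroxy acid 10 (not isolated)
Conditions: LiBH4, THF, 0 °C to rt; then 2 M HCl, rt
Reagents that add atoms: none
Why: Chemoselective ester reduction, since the lithium carboxylate formed first is inert to LiBH4 while the methyl ester is reduced, and acidification closes the δ-lactone whose carbonyl is the future C6 and whose CH2–O is the future C10, the C8 stereocentre being untouched.

Step 6
Reactants: 11 (S)-4-methyltetrahydro-2H-pyran-2-one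
Product: 12 (S)-5-hydroxy-N-methoxy-N,3-dimethylpentanamide
Conditions: MeNHOMe·HCl, AlMe3, CH2Cl2, 0 °C to rt
Reagents that add atoms: N,O-dimethylhydroxylamine hydrochloride, CNOC.Cl
Why: Weinreb aminolysis of the lactone by the aluminium amide opens the ring at the acyl C6–O bond and keeps C6 at the acyl oxidation level for later reduction to the aldehyde.

Step 7
Reactants: 12 (S)-5-hydroxy-N-methoxy-N,3-dimethylpentanamide
Product: 13 (S)-N-methoxy-N,3-dimethyl-5-oxopentanamide
Conditions: DMP, CH2Cl2, 0 °C to rt
Reagents that add atoms: none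
Why: Dess–Martin oxidation converts the primary C10 alcohol into the aldehyde under neutral conditions that leave the Weinreb amide alone and forestall relactonisation.

Step 8
Reactants: 13 (S)-N-methoxy-N,3-dimethyl-5-oxopentanamide
Product: 14 (3S,5E)-6-iodo-N-methoxy-N,3-dimethylhex-5-enamide
Conditions: CrCl2, CHI3, THF/dioxane, 0 °C to rt
Reagents that add atoms: iodoform, IC(I)I
Why: Takai iodo-olefination, in which the geminal dichromium species from iodoform adds to the aldehyde and anti-elimination of the β-oxido chromium intermediate gives the (E)-alkenyl iodide (C10=C11).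

Step 9
Reactants: 14 (3S,5E)-6-iodo-N-methoxy-N,3-dimethylhex-5-enamide
Product: 15 (3S,5E)-6-iodo-3-methylhex-5-enal
Conditions: DIBAL-H, THF, -78 °C; aq. Rochelle salt
Reagents that add atoms: none
Why: Reduction of the Weinreb amide stops at the chelated tetrahedral aluminate, which gives the C6 aldehyde on work-up, and the alkenyl iodide is inert at -78 °C.

Step 10
Reactants: 15 (3S,5E)-6-iodo-3-methylhex-5-enal; 16 2-(bromomethyl)acrylic acid
Product: 18 (6S,8E)-4-hydroxy-9-iodo-6-methyl-2-methylidenenon-8-enoic acid (epimers at the carbinol carbon), via allylindium bromide 17 (not isolated)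
Conditions: In powder, THF/H2O (1:1), rt; work-up at pH 4
Reagents that add atoms: none
Why: Indium-mediated Barbier allylation in water tolerates the free acid and the alkenyl iodide and forms the C5–C6 bond, while the new C6 carbinol forms without control and is oxidised to the ketone later.

Step 11
Reactants: 18 (6S,8E)-4-hydroxy-9-iodo-6-methyl-2-methylidenenon-8-enoic acid
Product: 20 (6S,8E)-4-[(tert-butyldimethylsilyl)oxy]-9-iodo-6-methyl-2-methylidenenon-8-enoic acid, via bis-silyl derivative 19 (not isolated)
Conditions: TBSCl, imidazole, DMF, rt; then K2CO3, MeOH/THF/H2O, 0 °C; work-up at pH 4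
Reagents that add atoms: tert-butyldimethylsilyl chloride, CC(C)(C)[Si](C)(C)Cl
Why: Exhaustive silylation followed by selective cleavage of the labile silyl ester (far less stable to carbonate than the silyl ether) gives the acid with C6–OH masked against γ-lactonisation.

Step 12
Reactants: 20 (6S,8E)-4-[(tert-butyldimethylsilyl)oxy]-9-iodo-6-methyl-2-methylidenenon-8-enoic acid; 8 (3R,4R)-4-{[(tert-butyldimethylsilyl)oxy]methyl}-5-methylhex-1-en-3-ol
Product: 22 ester of the C2 hydroxyl of 8 with acid 20, via mixed anhydride 21 (not isolated)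
Conditions: 2,4,6-trichlorobenzoyl chloride, Et3N, toluene, rt; then 8, DMAP, rt
Reagents that add atoms: none
Why: Yamaguchi esterification, in which DMAP attacks the mixed anhydride at the less hindered acrylic carbonyl and the acylpyridinium acylates the hindered secondary C2 hydroxyl with retention at C2.

Step 13
Reactants: 22 ester of the C2 hydroxyl of 8 with acid 20
Product: 23 (5R)-5-[(2R)-1-(tert-butyldimethylsilyloxy)-3-methylbutan-2-yl]-3-[(4S,6E)-2-(tert-butyldimethylsilyloxy)-7-iodo-4-methylhept-6-en-1-yl]furan-2(5H)-one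
Conditions: second-generation Grubbs catalyst RuCl2(=CHPh)(H2IMes)(PCy3) (5 mol %), toluene, 80 °C, 5 mM
Reagents that add atoms: none
Why: Ring-closing metathesis, in which the ruthenium carbene loads on the monosubstituted C3 vinyl group and closes the five-membered ring onto the 1,1-disubstituted acrylate to form C3=C4 of the butenolide, the (E)-alkenyl iodide being a poor metathesis partner.

Step 14
Reactants: 23 butenolide alkenyl iodide; 24 isopropenylboronic acid pinacol ester
Product: 25 (5R)-5-[(2R)-1-(tert-butyldimethylsilyloxy)-3-methylbutan-2-yl]-3-[(4S,6E)-2-(tert-butyldimethylsilyloxy)-4,8-dimethylnona-6,8-dien-1-yl]furan-2(5H)-one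
Conditions: PdCl2(dppf) (5 mol %), K3PO4 (aq.), THF, rt
Reagents that add atoms: none
Why: Suzuki–Miyaura coupling of the (E)-alkenyl iodide with the isopropenyl boronate forms C11–C12 with retention of the alkene geometry and installs the 2-methyl-1,3-diene under base mild enough for the butenolide and the silyl ethers.

Step 15
Reactants: 25 bis-silyl diene butenolide
Product: 26 (5R)-5-[(2R)-1-hydroxy-3-methylbutan-2-yl]-3-[(4S,6E)-2-hydroxy-4,8-dimethylnona-6,8-dien-1-yl]furan-2(5H)-one
Conditions: HF·pyridine, pyridine, THF, 0 °C to rt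
Reagents that add atoms: none
Why: Fluoride cleavage of both silyl ethers with buffered HF·pyridine frees the C14 and C6 hydroxyls without acid strong enough to harm the diene or the butenolide.

Step 16
Reactants: 26 diol
Product: 27 (2S)-2-{(2R)-4-[(4S,6E)-4,8-dimethyl-2-oxonona-6,8-dien-1-yl]-5-oxo-2,5-dihydrofuran-2-yl}-3-methylbutanal
Conditions: DMP (3 equiv), CH2Cl2, 0 °C to rt; used crude
Reagents that add atoms: none
Why: Dess–Martin oxidation of both alcohols in one operation gives the C14 aldehyde and the C6 ketone (removing the C6 epimer mixture) under non-basic conditions that should not epimerise C1 or shift the butenolide double bond.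

Step 17
Reactants: 27 keto aldehyde
Product: 28 C14 aldoxime of 27 (E/Z mixture)
Conditions: NH2OH·HCl (1.05 equiv), NaOAc, MeOH, -10 to 0 °C
Reagents that add atoms: hydroxylamine hydrochloride, NO.Cl
Why: Oxime condensation, in which one equivalent of hydroxylamine at low temperature reacts with the aldehyde much faster than with the dialkyl ketone and so gives the C14 aldoxime chemoselectively.

Step 18
Reactants: 28 C14 aldoxime
Product: 31 isoxazoline-bridged 14-membered carbocycle (O–N bridge from C12 to C14; 12S), via hydroximoyl chloride 29 (not isolated), via nitrile oxide 30 (not isolated)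
Conditions: aq. NaOCl, CH2Cl2, 0 °C to rt, slow addition of 28 (final about 1 mM)
Reagents that add atoms: none
Why: Hypochlorite chlorinates the aldoxime to hydroximoyl chloride 29, which loses HCl to nitrile oxide 30; this adds in a concerted suprafacial [3+2] step across the terminal C12=C13 bond, the dipole carbon C14 bonding to the unsubstituted C13 and the dipole oxygen to the substituted C12, as is general for 1,1-disubstituted alkenes and for 1,3-dienes. The closest known reaction type is the intramolecular nitrile oxide–alkene cycloaddition used as a macrocyclisation, with later cleavage of the isoxazoline to a β-hydroxy ketone. The isoxazoline closes as the five-membered cycloadduct and the 14-membered carbocycle closes at the same time in the endo (bridged) mode, both alkene carbons lying inside the new ring, which is the normal outcome for long tethers because the intermolecular regiochemistry is kept. C12 is the only new stereocentre and its configuration (12S needed) is decided by the folding of the macrocyclic transition state, shaped by C1, C2, C8, the flat butenolide and the s-trans diene; this face selectivity is the unsecured point of the step. Site selectivity is secured by the substrate, because C12=C13 is the only terminal alkene, C10=C11 is 1,2-disubstituted and less reactive, and the butenolide C3=C4 bond cannot be reached without a four-membered ring or a bridgehead C=N bond. Ring closure has to outrun furoxan formation, which slow addition at high dilution and the α-branching at C1 should ensure.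

Step 19
Reactants: 31 isoxazoline-bridged carbocycle
Product: 33 (12S)-12-hydroxy-6,14-diketone of the carbocycle (β-hydroxy ketone), via β-hydroxy imine 32 (not isolated)
Conditions: Mo(CO)6, MeCN/H2O (10:1), 80 °C
Reagents that add atoms: water, O
Why: Zerovalent molybdenum cleaves the weak N–O bond reductively and water hydrolyses the β-hydroxy imine, which unmasks the C14 ketone and the tertiary C12 hydroxyl with retention at C12 (the C12–O bond is not touched) while the alkenes, the C6 ketone and the butenolide are left alone.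

Step 20
Reactants: 33 β-hydroxy ketone
Product: 34 (12S,14S)-12,14-diol of the carbocycle (1,3-anti)
Conditions: Me4NBH(OAc)3, MeCN/AcOH (1:1), -30 to -20 °C
Reagents that add atoms: none
Why: Saksena–Evans anti-reduction, in which the C12 hydroxyl exchanges onto boron and delivers hydride intramolecularly through a chair transition state to the C14 carbonyl, setting C14 anti to C12–OH (14S), while the C6 ketone has no hydroxyl to bind the reagent and is not reduced by triacetoxyborohydride.

Step 21
Reactants: 34 anti-1,3-diol
Product: 35 CNP0200490.2 (target)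
Conditions: Ac2O, pyridine, DMAP (cat.), CH2Cl2, 0 °C to rt
Reagents that add atoms: acetic anhydride, CC(=O)OC(C)=O
Why: DMAP-catalysed acetylation acylates the secondary C14 hydroxyl, the tertiary C12 hydroxyl being too hindered to react under these conditions.

**Compound list**

1 | (S)-4-benzyloxazolidin-2-one | O=C1N[C@@H](Cc2ccccc2)CO1 | starting material
2 | isovaleryl chloride (3-methylbutanoyl chloride) | CC(C)CC(Cl)=O | starting material
3 | (S)-4-benzyl-3-(3-methylbutanoyl)oxazolidin-2-one | CC(C)CC(=O)N1[C@@H](Cc2ccccc2)COC1=O | intermediate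
4 | acrolein | C=CC=O | starting material
5 | (Z)-dibutylboron enolate of 3 | CCCCB(CCCC)O/C(=C\C(C)C)N1[C@@H](Cc2ccccc2)COC1=O | intermediate (not isolated)
6 | (S)-4-benzyl-3-[(2S,3R)-3-hydroxy-2-isopropylpent-4-enoyl]oxazolidin-2-one | O=C(N1[C@@H](Cc2ccccc2)COC1=O)[C@@H](C(C)C)[C@H](O)C=C | intermediate
7 | (2R,3R)-2-isopropylpent-4-ene-1,3-diol | OC[C@@H](C(C)C)[C@H](O)C=C | intermediate
8 | (3R,4R)-4-{[(tert-butyldimethylsilyl)oxy]methyl}-5-methylhex-1-en-3-ol | CC(C)(C)[Si](C)(C)OC[C@@H](C(C)C)[C@H](O)C=C | intermediate
9 | methyl hydrogen (R)-3-methylglutarate | COC(=O)C[C@H](C)CC(=O)O | starting material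
10 | (S)-5-hydroxy-3-methylpentanoic acid | OCC[C@H](C)CC(=O)O | intermediate (not isolated)
11 | (S)-4-methyltetrahydro-2H-pyran-2-one | O=C1C[C@@H](C)CCO1 | intermediate
12 | (S)-5-hydroxy-N-methoxy-N,3-dimethylpentanamide | CON(C)C(=O)C[C@@H](C)CCO | intermediate
13 | (S)-N-methoxy-N,3-dimethyl-5-oxopentanamide | CON(C)C(=O)C[C@@H](C)CC=O | intermediate
14 | (3S,5E)-6-iodo-N-methoxy-N,3-dimethylhex-5-enamide | CON(C)C(=O)C[C@@H](C)C/C=C/I | intermediate
15 | (3S,5E)-6-iodo-3-methylhex-5-enal | O=CC[C@@H](C)C/C=C/I | intermediate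
16 | 2-(bromomethyl)acrylic acid | OC(=O)C(=C)CBr | starting material
17 | (2-carboxyallyl)indium dibromide (allylindium reagent, drawn as RInBr2) | OC(=O)C(=C)C[In](Br)Br | intermediate (not isolated)
18 | (6S,8E)-4-hydroxy-9-iodo-6-methyl-2-methylidenenon-8-enoic acid (C4 epimers; C4 is C6 of the carbocycle) | OC(=O)C(=C)CC(O)C[C@@H](C)C/C=C/I | intermediate
19 | tert-butyldimethylsilyl (6S,8E)-4-[(tert-butyldimethylsilyl)oxy]-9-iodo-6-methyl-2-methylidenenon-8-enoate (C4 epimers) | C=C(CC(O[Si](C)(C)C(C)(C)C)C[C@@H](C)C/C=C/I)C(=O)O[Si](C)(C)C(C)(C)C | intermediate (not isolated)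
20 | (6S,8E)-4-[(tert-butyldimethylsilyl)oxy]-9-iodo-6-methyl-2-methylidenenon-8-enoic acid (C4 epimers) | OC(=O)C(=C)CC(O[Si](C)(C)C(C)(C)C)C[C@@H](C)C/C=C/I | intermediate
21 | mixed anhydride of 20 with 2,4,6-trichlorobenzoic acid | C=C(CC(O[Si](C)(C)C(C)(C)C)C[C@@H](C)C/C=C/I)C(=O)OC(=O)c1c(Cl)cc(Cl)cc1Cl | intermediate (not isolated)
22 | (3R,4R)-4-{[(tert-butyldimethylsilyl)oxy]methyl}-5-methylhex-1-en-3-yl (6S,8E)-4-[(tert-butyldimethylsilyl)oxy]-9-iodo-6-methyl-2-methylidenenon-8-enoate (C6 epimers) | CC(C)(C)[Si](C)(C)OC[C@@H](C(C)C)[C@H](OC(=O)C(=C)CC(O[Si](C)(C)C(C)(C)C)C[C@@H](C)C/C=C/I)C=C | intermediate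
23 | (5R)-5-[(2R)-1-(tert-butyldimethylsilyloxy)-3-methylbutan-2-yl]-3-[(4S,6E)-2-(tert-butyldimethylsilyloxy)-7-iodo-4-methylhept-6-en-1-yl]furan-2(5H)-one (C6 epimers) | CC(C)(C)[Si](C)(C)OC[C@@H](C(C)C)[C@@H]1OC(=O)C(CC(O[Si](C)(C)C(C)(C)C)C[C@@H](C)C/C=C/I)=C1 | intermediate
24 | isopropenylboronic acid pinacol ester | CC(=C)B1OC(C)(C)C(C)(C)O1 | starting material
25 | (5R)-5-[(2R)-1-(tert-butyldimethylsilyloxy)-3-methylbutan-2-yl]-3-[(4S,6E)-2-(tert-butyldimethylsilyloxy)-4,8-dimethylnona-6,8-dien-1-yl]furan-2(5H)-one (C6 epimers) | CC(C)(C)[Si](C)(C)OC[C@@H](C(C)C)[C@@H]1OC(=O)C(CC(O[Si](C)(C)C(C)(C)C)C[C@@H](C)C/C=C/C(C)=C)=C1 | intermediate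
26 | (5R)-5-[(2R)-1-hydroxy-3-methylbutan-2-yl]-3-[(4S,6E)-2-hydroxy-4,8-dimethylnona-6,8-dien-1-yl]furan-2(5H)-one (C6 epimers) | OC[C@@H](C(C)C)[C@@H]1OC(=O)C(CC(O)C[C@@H](C)C/C=C/C(C)=C)=C1 | intermediate
27 | (2S)-2-{(2R)-4-[(4S,6E)-4,8-dimethyl-2-oxonona-6,8-dien-1-yl]-5-oxo-2,5-dihydrofuran-2-yl}-3-methylbutanal | O=C[C@@H](C(C)C)[C@@H]1OC(=O)C(CC(=O)C[C@@H](C)C/C=C/C(C)=C)=C1 | intermediate
28 | C14 aldoxime of 27 (E/Z mixture; C1, C2, C8 as in the target) | ON=C[C@@H](C(C)C)[C@@H]1OC(=O)C(=C1)CC(=O)C[C@@H](C)C/C=C/C(C)=C | intermediate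
29 | C14 hydroximoyl chloride of 28 | ON=C(Cl)[C@@H](C(C)C)[C@@H]1OC(=O)C(=C1)CC(=O)C[C@@H](C)C/C=C/C(C)=C | intermediate (not isolated)
30 | C14 nitrile oxide | [O-][N+]#C[C@@H](C(C)C)[C@@H]1OC(=O)C(=C1)CC(=O)C[C@@H](C)C/C=C/C(C)=C | intermediate (not isolated)
31 | isoxazoline-bridged 14-membered carbocycle (O on C12, C14=N; 12S; C6 ketone; butenolide at C2–C4; (E)-C10=C11) | O1N=C2C[C@@]1(C)/C=C/C[C@H](C)CC(=O)CC3=C[C@@H](OC3=O)[C@@H]2C(C)C | intermediate
32 | (12S)-12-hydroxy-14-imino-6-oxo carbocycle (β-hydroxy imine) | N=C1C[C@](C)(O)/C=C/C[C@H](C)CC(=O)CC2=C[C@@H](OC2=O)[C@@H]1C(C)C | intermediate (not isolated)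
33 | (12S)-12-hydroxy-6,14-dioxo carbocycle (β-hydroxy ketone) | O=C1C[C@](C)(O)/C=C/C[C@H](C)CC(=O)CC2=C[C@@H](OC2=O)[C@@H]1C(C)C | intermediate
34 | (12S,14S)-12,14-dihydroxy-6-oxo carbocycle (1,3-anti diol) | O[C@H]1C[C@](C)(O)/C=C/C[C@H](C)CC(=O)CC2=C[C@@H](OC2=O)[C@@H]1C(C)C | intermediate
35 | CNP0200490.2: (1R,2R,8S,10E,12S,14S)-14-acetoxy-12-hydroxy-1-isopropyl-8,12-dimethyl-6-oxo carbocycle with the C2–O–C(=O)–C4 butenolide | CC(=O)O[C@H]1C[C@](C)(O)/C=C/C[C@H](C)CC(=O)CC2=C[C@@H](OC2=O)[C@@H]1C(C)C | target

**Step count**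

Total: 21 steps. Longest linear sequence: 17 steps (steps 5–21, from 9). The west branch (steps 1–4) joins at step 12.

**Steps most likely to fail**

1. Step 18. The macrocyclic transition state may discriminate poorly between the two faces of C12=C13 and give the wrong or a mixed C12 configuration. Dimerisation of the nitrile oxide to furoxans may compete with ring closure, and hypochlorite may chlorinate the C5 methylene between ketone and butenolide or attack the butenolide.
 The fallback keeps C6 as an sp3 carbinol during ring closure and avoids hypochlorite. It sets out from diol 26. TEMPO (cat.) and PhI(OAc)2 in CH2Cl2 oxidise only the primary C14 alcohol to the hydroxy aldehyde F1. NH2OH·HCl and NaOAc give the hydroxy aldoxime F2, with no ketone present to compete. NCS in DMF gives the hydroximoyl chloride F3. Slow addition of F3 to Et3N in CH2Cl2 at high dilution releases the nitrile oxide F4, which closes to the C6-hydroxy isoxazoline macrocycle F5. DMP then oxidises C6, and the route is rejoined at 31. The sp3 centre at C6 changes the folding of the C5–C9 tether, and the two C6 epimers, separable at F1, are two independently biased substrates for the face selection.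

2. Step 17. Condensation at the unhindered C6 ketone may compete with the α-branched C14 aldehyde and give ketoxime or bis-oxime, and hydroxylamine may add to the butenolide.
 The fallback makes the nitrile oxide from the carboxylic acid level. It sets out from keto aldehyde 27. Pinnick oxidation (NaClO2, NaH2PO4, 2-methylbut-2-ene, t-BuOH/H2O) converts only the aldehyde into the keto acid F6. EDC coupling with O-(tert-butyldiphenylsilyl)hydroxylamine gives the O-silyl hydroxamate F7. Tf2O and Et3N at -40 °C under high dilution convert it through the O-triflyl hydroximate F8 into nitrile oxide 30 (dehydration of O-silylated hydroxamic acids is an established nitrile oxide synthesis). The route is rejoined there and continues to 31.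

3. Step 20. Exchange of the tertiary C12 hydroxyl onto boron may be slow, or the macrocycle may override the chair transition state, so that hydride delivery gives the syn diol or a mixture at C14.
 The fallback reduces syn and then inverts. It sets out from β-hydroxy ketone 33. Catecholborane in THF at -10 °C, a syn-selective reduction of β-hydroxy ketones that leaves the isolated C6 ketone alone, gives the (12S,14R) syn diol F9. A Mitsunobu reaction with acetic acid (PPh3, DIAD, toluene) inverts C14 and installs the acetate in the same step, the tertiary C12 hydroxyl being inert. The route is rejoined at target 35.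

**Further compounds**

F1 | step 18 | C6-hydroxy C14 aldehyde (C6 epimers) | O=C[C@@H](C(C)C)[C@@H]1OC(=O)C(CC(O)C[C@@H](C)C/C=C/C(C)=C)=C1
F2 | step 18 | C6-hydroxy C14 aldoxime | ON=C[C@@H](C(C)C)[C@@H]1OC(=O)C(CC(O)C[C@@H](C)C/C=C/C(C)=C)=C1
F3 | step 18 | C6-hydroxy C14 hydroximoyl chloride | ON=C(Cl)[C@@H](C(C)C)[C@@H]1OC(=O)C(CC(O)C[C@@H](C)C/C=C/C(C)=C)=C1
F4 | step 18 | C6-hydroxy C14 nitrile oxide | [O-][N+]#C[C@@H](C(C)C)[C@@H]1OC(=O)C(CC(O)C[C@@H](C)C/C=C/C(C)=C)=C1
F5 | step 18 | C6-hydroxy isoxazoline-bridged carbocycle | O1N=C2C[C@@]1(C)/C=C/C[C@H](C)CC(O)CC3=C[C@@H](OC3=O)[C@@H]2C(C)C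
F6 | step 17 | C14 carboxylic acid with C6 ketone | OC(=O)[C@@H](C(C)C)[C@@H]1OC(=O)C(CC(=O)C[C@@H](C)C/C=C/C(C)=C)=C1
F7 | step 17 | O-(tert-butyldiphenylsilyl) hydroxamate of F6 | CC(C)(C)[Si](c1ccccc1)(c1ccccc1)ONC(=O)[C@@H](C(C)C)[C@@H]1OC(=O)C(CC(=O)C[C@@H](C)C/C=C/C(C)=C)=C1
F8 | step 17 | O-triflyl hydroximate of F7 | CC(C)(C)[Si](c1ccccc1)(c1ccccc1)ON=C(OS(=O)(=O)C(F)(F)F)[C@@H](C(C)C)[C@@H]1OC(=O)C(CC(=O)C[C@@H](C)C/C=C/C(C)=C)=C1
F9 | step 20 | (12S,14R)-12,14-dihydroxy-6-oxo carbocycle (1,3-syn diol) | O[C@@H]1C[C@](C)(O)/C=C/C[C@H](C)CC(=O)CC2=C[C@@H](OC2=O)[C@@H]1C(C)C
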